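(Readings and results are calculated for substances that don't exist; the scatter is artificial.)

Monomer enters chains slowly: the zeta run needs 10.0 h to put 72.2% of its charge there, and the theta run reads 66.9% at 10.0 h.

| setting | zeta | theta | north-east | south |
|---|---|---|---|---|
| free monomer | 0.20 M | 0.20 M | 0.20 M | 0.20 M |
| transfer agent | 0.060 M | 0.060 M | 0.0600 M | 0.120 M |
| protic impurity | 0.010 M | 0.0050 M | 0.0100 M | 0.0100 M |
| initiator | 3 mM | 2 mM | 2.0 mM | 2.0 mM |
| remark | run made earlier | run made earlier |  |  |
| time |  |  | 15 h | 15 h |

| run | time / h | monomer in chains / % |
|---|---|---|
| zeta | 1.33 | 24.4 |
| zeta | 2.50 | 45.8 |
| zeta | 4.00 | 59.5 |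
| zeta | 5.00 | 66.3 |
| zeta | 6.00 | 66.1 |
| zeta | 8.00 | 70.3 |
| zeta | 10.0 | 72.2 |
| theta | 0.667 | 7.9 |
| theta | 1.00 | 12.3 |
| theta | 1.50 | 21.1 |
| theta | 2.50 | 36.2 |
| theta | 4.00 | 50.1 |
| theta | 6.00 | 60.5 |
| theta | 10.0 | 66.9 |

(each reading ± 1 percentage point)

- the average divides the monomer in chains by the number of chains begun, living and dead together
- the earlier runs were read with a standard deviation of 1 percentage point
- the earlier runs do not show the number of chains; that part of a forecast is a guess
- no earlier run changes the charge of transfer agent; that part of a forecast is a guess

- which of the two ends with the longer chains by the average number of monomer units in a chain (chains begun, living or dead) ("neither" if they lie within 10%) (north-east / south / neither)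
- average number of monomer units in a chain (chains begun, living or dead) at the end, north-east
- average number of monomer units in a chain (chains begun, living or dead) at the end, south

The bench rule for length has no clock in it. Each initiator begins one chain and the monomer is shared among them, so the length equals free monomer charged over initiator charged, the charge ratio, 100 in north-east and south alike (the target degree of polymerisation). In logarithms:

log length = log c(free monomer) − log c(initiator) = 2.00

Two ratios mark the border of this rule. Protic impurity stands at 3.33 times the initiator in the zeta run, yet chains fill there, so impurity does not take initiator one for one. But the theta run, charged with north-east's initiator, reads 66.9%, so the rule needs a term for monomer outside chains and one for initiator that begins none: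

log length = 2.00 + log(share of monomer in chains) − log(share of initiator beginning a chain)

The first term, from that reading, is −0.175, a factor of 1.49, and here the plain rule stops being exact. The second term is unread, and a share below one raises the length. The reckoning here therefore takes 66.9 as a low estimate for north-east; the readings give no upper mark, so about 100 is a guess. South carries twice the transfer agent, but no run varies it; dead chains stay counted, so the guess is that south lies within 10%: neither.

The forecast differs, with north-east longer, 40 against 28: “The impurity-independent part may come from the transfer agent, but that is a guess.”

The flask gives neither: 103 in north-east, 97.6 in south.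

    free monomer + initiator → spent initiator (k = 0.0280 M⁻¹ min⁻¹)
    protic impurity + free monomer → quenched substrate (k = 0.250 M⁻¹ min⁻¹)
    free monomer + living end → monomer in chains + living end, rate k3*[living end]*[free monomer] (k = 4.90 M⁻¹ min⁻¹)
    living end + transfer agent → dead chain (kL = 0.0150 M⁻¹ min⁻¹)
    free monomer + initiator → living end + monomer in chains (k = 0.0580 M⁻¹ min⁻¹)
    free monomer → uncatalysed product (k = 0.00170 min⁻¹)

In north-east at 15.0 h, free monomer goes into chains at 1.8 times the rate at which it turns into uncatalysed product, and 65.8% stands in chains against 28.4% of that product, with the length 103 beside a charge ratio of 100. The neighbour flask with 0.500 mM of initiator, charge ratio 400, holds more uncatalysed product (53.2%) than monomer in chains (33.9%), and reaches half of that ratio, a length of 202.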